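**Plan**

1. Numbering used throughout: C9' is the lactone carbonyl, C7 the lactone carbinol carbon (pyrogallol ring), C8 and C8' the ring-fusion carbons (C8' next to C9'), C9 the ether CH2, C7' the ether carbon (catechol ring). The enabling feature is that C9 sits between the ether oxygen and C8, and benzylic C7 sits between C8 and the lactone oxygen, so a C8=C7 styrene can be spanned by an O-CH2 cation on the C7' oxygen and by the acyl oxygen of C9'.
2. Retrosynthesis: once the phenols are unmasked, O-C9, C9-C8 and O(acyl)-C7 are cut together, which opens both rings to a syn-aldol imide plus formaldehyde. Then C7'-C8' (aldol), N-C9' (auxiliary) and C7=C8 (Wittig) are cut.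
3. Forward: Wittig acid, N-acylation, boron aldol, then one cationic cascade that closes the tetrahydrofuran first (C8-C9) and the lactone second (O-C7). Two deprotections finish the route.
4. Stereochemistry: C7' and C8' come from the auxiliary-controlled syn-aldol. C8 and C7 are set in the cascade (cis fusion forced by the lactone closure, exo aryl by anti addition across the E alkene).

Key step: step 4

Remark: paraformaldehyde is taken as the source of monomeric formaldehyde (compound 12), and acid 4 is assumed to be freed of its minor Z isomer by crystallisation.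

**Step 1**
Reactants: 1 3,4,5-tris(benzyloxy)benzaldehyde; 2 (2-carboxyethyl)triphenylphosphonium bromide
Product: 4 (E)-4-[3,4,5-tris(benzyloxy)phenyl]but-3-enoic acid, via carboxylate ylide 3 (not isolated)
Conditions: 2, NaN(SiMe3)2 (2.2 equiv), THF, 0 °C; then 1, −78 °C → rt; 1 M HCl work-up; recrystallisation
Reagents that add atoms: none
Why: Wittig olefination with the carboxylate-bearing ylide, which with aromatic aldehydes should give the β,γ-unsaturated acid mainly as the E isomer, the double bond staying in conjugation with the aryl ring and not with the carboxyl group.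

**Step 2**
Reactants: 4 (E)-4-[3,4,5-tris(benzyloxy)phenyl]but-3-enoic acid; 5 (S)-4-benzyl-2-oxazolidinone
Product: 7 (S)-4-benzyl-3-{(E)-4-[3,4,5-tris(benzyloxy)phenyl]but-3-enoyl}oxazolidin-2-one, via mixed pivalic anhydride 6 (not isolated)
Conditions: PivCl, Et3N, THF, −20 °C; then 5, LiCl, −20 °C → rt
Reagents that add atoms: none
Why: N-acylation of the oxazolidinone through the mixed pivalic anhydride under LiCl/Et3N activation, a mild protocol without strong base that should leave the β,γ double bond in place.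

**Step 3**
Reactants: 7 (S)-4-benzyl-3-{(E)-4-[3,4,5-tris(benzyloxy)phenyl]but-3-enoyl}oxazolidin-2-one; 8 3,4-diacetoxybenzaldehyde
Product: 11 (4S)-4-benzyl-3-{(2S,3E)-2-[(S)-(3,4-diacetoxyphenyl)(hydroxy)methyl]-4-[3,4,5-tris(benzyloxy)phenyl]but-3-enoyl}oxazolidin-2-one, via dibutylboron Z-dienolate 9 (not isolated), via dibutylboron aldolate 10 (not isolated)
Conditions: Bu2BOTf, iPr2NEt, CH2Cl2, −78 → 0 °C; then 8, −78 → 0 °C; pH 7 phosphate buffer/MeOH, 0 °C → rt (no H2O2)
Reagents that add atoms: none
Why: Evans syn-aldol, in which the Z boron dienolate reacts at its α carbon through a closed chair transition state with the auxiliary carbonyl turned away from the enolate oxygen and the benzyl group shielding one face, which should set C8' (S) and C7' (S) syn; peroxide is left out of the work-up to spare the aryl acetates.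

**Step 4**
Reactants: 11 (4S)-4-benzyl-3-{(2S,3E)-2-[(S)-(3,4-diacetoxyphenyl)(hydroxy)methyl]-4-[3,4,5-tris(benzyloxy)phenyl]but-3-enoyl}oxazolidin-2-one; 12 formaldehyde (used as paraformaldehyde)
Product: 16 (3S,3aR,6S,6aS)-6-(3,4-diacetoxyphenyl)-3-[3,4,5-tris(benzyloxy)phenyl]tetrahydro-1H,3H-furo[3,4-c]furan-1-one, via O-methylene oxocarbenium triflate 13 (not isolated), via C7 benzylic cation triflate 14 (not isolated), via cyclic iminium ether triflate 15 (not isolated)
Conditions: (CH2O)n (3 equiv), Me3SiOTf (2.5 equiv), 2,6-di-tert-butyl-4-methylpyridine (1.2 equiv), CH2Cl2, −40 → 0 °C; then sat. aq. NaHCO3/THF, rt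
Reagents that add atoms: water (O)
Why: Me3SiOTf converts the formaldehyde hemiacetal of the C7' hydroxyl into the O-CH2 oxocarbenium ion 13, the E-styrene attacks it through C8 (the carbon remote from the aryl ring) so that the tetrahydrofuran closes 5-exo-trig and the charge arrives at C7 as the trialkoxybenzyl cation 14, and the imide carbonyl oxygen on C8' then closes the γ-lactone onto C7 (five-membered cation capture, formally 5-endo with respect to the former C8=C7 bond) to give iminium ether 15, which aqueous bicarbonate hydrolyses to lactone 16 and the free oxazolidinone. The closest known reaction types are the oxonium-Prins cyclisation of styrenyl homoallylic alcohols to 2,3-disubstituted tetrahydrofurans with capture of the benzylic cation by a tethered oxygen nucleophile, and the halolactonisation of N-acyl oxazolidinones for the acyl-oxygen capture with loss of the auxiliary. C8 (R, cis ring fusion) is controlled by the two tethers fixed on the aldol-derived centres: C9 comes from the C7' oxygen onto one alkene face and the acyl oxygen on C8' can reach C7 only from the other, which is possible only in the rotamer leading to the cis-fused bicycle, while a cation formed with the other C8 configuration cannot lactonise and should return by retro-Prins fragmentation. C7 (S, aryl exo) follows from this anti addition across the E alkene and is also the convex-face, thermodynamically preferred position should the benzylic cation live long enough to rotate. The step needs attack through C8 and not C7 (5-exo over 6-endo), secured by benzylic stabilisation from the tribenzyloxyphenyl ring, and configurational integrity at C7', secured by the two acetates, which make that aryl ring a poor donor so that the C7' carbinol neither ionises nor scrambles by 2-oxonia-Cope rearrangement. The hindered pyridine takes up TfOH so that the styrene is not protonated before C9 arrives.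

**Step 5**
Reactants: 16 (3S,3aR,6S,6aS)-6-(3,4-diacetoxyphenyl)-3-[3,4,5-tris(benzyloxy)phenyl]tetrahydro-1H,3H-furo[3,4-c]furan-1-one
Product: 17 (3S,3aR,6S,6aS)-6-(3,4-dihydroxyphenyl)-3-[3,4,5-tris(benzyloxy)phenyl]tetrahydro-1H,3H-furo[3,4-c]furan-1-one
Conditions: NH4OAc, MeOH/H2O (4:1), rt
Reagents that add atoms: none
Why: Chemoselective neutral solvolysis of aryl acetates by ammonium acetate in aqueous methanol, which should leave the γ-lactone, the benzyl ethers and both benzylic C-O bonds untouched.

**Step 6**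
Reactants: 17 (3S,3aR,6S,6aS)-6-(3,4-dihydroxyphenyl)-3-[3,4,5-tris(benzyloxy)phenyl]tetrahydro-1H,3H-furo[3,4-c]furan-1-one
Product: 18 (3S,3aR,6S,6aS)-6-(3,4-dihydroxyphenyl)-3-(3,4,5-trihydroxyphenyl)tetrahydro-1H,3H-furo[3,4-c]furan-1-one (CNP0290035.1; 7S,8R,7'S,8'S in the numbering above)
Conditions: H2 (1 atm), 10% Pd/C, EtOAc/MeOH (4:1), rt, stopped at full conversion
Reagents that add atoms: none
Why: Catalytic hydrogenolysis of aryl benzyl ethers, which under neutral conditions at 1 atm should be much faster than cleavage of the benzylic lactone and cyclic ether C-O bonds, so the four stereocentres stay as set.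

**Compound list**

1 | 3,4,5-tris(benzyloxy)benzaldehyde | O=Cc1cc(OCc2ccccc2)c(OCc2ccccc2)c(OCc2ccccc2)c1 | starting material
2 | (2-carboxyethyl)triphenylphosphonium bromide | OC(=O)CC[P+](c1ccccc1)(c1ccccc1)c1ccccc1.[Br-] | starting material
3 | sodium 3-(triphenylphosphoranylidene)propanoate (carboxylate ylide) | [Na+].[O-]C(=O)CC=P(c1ccccc1)(c1ccccc1)c1ccccc1 | intermediate
4 | (E)-4-[3,4,5-tris(benzyloxy)phenyl]but-3-enoic acid | OC(=O)C/C=C/c1cc(OCc2ccccc2)c(OCc2ccccc2)c(OCc2ccccc2)c1 | intermediate
5 | (S)-4-benzyl-2-oxazolidinone | O=C1OC[C@H](Cc2ccccc2)N1 | starting material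
6 | (E)-4-[3,4,5-tris(benzyloxy)phenyl]but-3-enoic pivalic anhydride | CC(C)(C)C(=O)OC(=O)C/C=C/c1cc(OCc2ccccc2)c(OCc2ccccc2)c(OCc2ccccc2)c1 | intermediate
7 | (S)-4-benzyl-3-{(E)-4-[3,4,5-tris(benzyloxy)phenyl]but-3-enoyl}oxazolidin-2-one | O=C1OC[C@H](Cc2ccccc2)N1C(=O)C/C=C/c1cc(OCc2ccccc2)c(OCc2ccccc2)c(OCc2ccccc2)c1 | intermediate
8 | 3,4-diacetoxybenzaldehyde | CC(=O)Oc1ccc(C=O)cc1OC(C)=O | starting material
9 | Z dibutylboron dienolate of 7 (O-boryl, enolate oxygen cis to the styryl group) | O=C1OC[C@H](Cc2ccccc2)N1/C(OB(CCCC)CCCC)=C/C=C/c1cc(OCc2ccccc2)c(OCc2ccccc2)c(OCc2ccccc2)c1 | intermediate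
10 | dibutylboron aldolate of 11 (O-boryl at C7') | O=C1OC[C@H](Cc2ccccc2)N1C(=O)[C@@H](/C=C/c1cc(OCc2ccccc2)c(OCc2ccccc2)c(OCc2ccccc2)c1)[C@H](OB(CCCC)CCCC)c1ccc(OC(C)=O)c(OC(C)=O)c1 | intermediate
11 | (4S)-4-benzyl-3-{(2S,3E)-2-[(S)-(3,4-diacetoxyphenyl)(hydroxy)methyl]-4-[3,4,5-tris(benzyloxy)phenyl]but-3-enoyl}oxazolidin-2-one (syn-aldol imide) | O=C1OC[C@H](Cc2ccccc2)N1C(=O)[C@@H](/C=C/c1cc(OCc2ccccc2)c(OCc2ccccc2)c(OCc2ccccc2)c1)[C@H](O)c1ccc(OC(C)=O)c(OC(C)=O)c1 | intermediate
12 | formaldehyde (used as paraformaldehyde) | C=O | starting material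
13 | O-methylene oxocarbenium triflate of 11 (C7'-O+=CH2) | O=C1OC[C@H](Cc2ccccc2)N1C(=O)[C@@H](/C=C/c1cc(OCc2ccccc2)c(OCc2ccccc2)c(OCc2ccccc2)c1)[C@H]([O+]=C)c1ccc(OC(C)=O)c(OC(C)=O)c1.[O-]S(=O)(=O)C(F)(F)F | intermediate
14 | C7 benzylic cation triflate: 2-aryl-3-acyl tetrahydrofuran (2,3-trans, 3,4-cis) carrying the aryl-CH+ group on C8, imide intact | O=C1OC[C@H](Cc2ccccc2)N1C(=O)[C@@H]1[C@@H](c2ccc(OC(C)=O)c(OC(C)=O)c2)OC[C@@H]1[CH+]c1cc(OCc2ccccc2)c(OCc2ccccc2)c(OCc2ccccc2)c1.[O-]S(=O)(=O)C(F)(F)F | intermediate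
15 | cyclic iminium ether triflate: bicyclic skeleton of 16 with C9' bound as C=N+ to the oxazolidinone nitrogen | O=C3OC[C@H](Cc4ccccc4)[N+]3=C1O[C@H](c5cc(OCc6ccccc6)c(OCc6ccccc6)c(OCc6ccccc6)c5)[C@H]2CO[C@H](c7ccc(OC(C)=O)c(OC(C)=O)c7)[C@@H]12.[O-]S(=O)(=O)C(F)(F)F | intermediate
16 | (3S,3aR,6S,6aS)-6-(3,4-diacetoxyphenyl)-3-[3,4,5-tris(benzyloxy)phenyl]tetrahydro-1H,3H-furo[3,4-c]furan-1-one | O=C1O[C@H](c3cc(OCc4ccccc4)c(OCc4ccccc4)c(OCc4ccccc4)c3)[C@H]2CO[C@H](c3ccc(OC(C)=O)c(OC(C)=O)c3)[C@@H]12 | intermediate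
17 | (3S,3aR,6S,6aS)-6-(3,4-dihydroxyphenyl)-3-[3,4,5-tris(benzyloxy)phenyl]tetrahydro-1H,3H-furo[3,4-c]furan-1-one | O=C1O[C@H](c3cc(OCc4ccccc4)c(OCc4ccccc4)c(OCc4ccccc4)c3)[C@H]2CO[C@H](c3ccc(O)c(O)c3)[C@@H]12 | intermediate
18 | (3S,3aR,6S,6aS)-6-(3,4-dihydroxyphenyl)-3-(3,4,5-trihydroxyphenyl)tetrahydro-1H,3H-furo[3,4-c]furan-1-one (cis-fused, both aryl groups exo) | O=C1O[C@H](c2cc(O)c(O)c(O)c2)[C@H]2CO[C@H](c3ccc(O)c(O)c3)[C@@H]12 | target

**Step count and risks**

Total step count: 6. Longest linear sequence: 6 steps (1 → 4 → 7 → 11 → 16 → 17 → 18).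

Steps most likely to fail:

1. Step 4. Capture of the C7 cation by the weakly nucleophilic imide oxygen may lose out to elimination or external capture. The cyclisation may also proceed through the rotamer whose C8 configuration cannot lactonise, and excess formaldehyde may insert as an oligomer or substitute the electron-rich tribenzyloxyphenyl ring.

2. Step 6. Over-reduction, that is hydrogenolysis of the benzylic lactone C7-O bond or of the C7'-O ether bond, may compete with debenzylation once the phenols are free. Fallback, from 17 directly to 18 by non-reductive debenzylation: BCl3 with pentamethylbenzene as benzyl-cation scavenger in CH2Cl2 at −78 °C, followed by methanol quench. This makes no new compound (F0).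

3. Step 3. The aryl-conjugated dienolate may react sluggishly or partly through its γ carbon, and the aldolate may suffer retro-aldol cleavage or loss of aryl acetate while boron is removed. Fallback, from 5, 8 and 1 back to 11, with the aryl ring attached after the aldol: 5 is acylated (n-BuLi, crotonyl chloride, THF, −78 °C) to N-crotonyl imide F1. Its deconjugative boron syn-aldol (Bu2BOTf, Et3N, then 8, same peroxide-free work-up) should give the α-vinyl syn-aldol F2 with the same C7' and C8' configuration. Aldehyde 1 is methylenated (Ph3PCH3Br, KOtBu, THF) to 3,4,5-tris(benzyloxy)styrene F3. Cross-metathesis of F2 with F3 (second-generation Grubbs catalyst RuCl2(=CHPh)(H2IMes)(PCy3), CH2Cl2, 40 °C) should give the E styrene 11.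

**Further compounds**

F0 | step 6 | none | none
F1 | step 3 | (S)-4-benzyl-3-[(E)-but-2-enoyl]oxazolidin-2-one | O=C1OC[C@H](Cc2ccccc2)N1C(=O)/C=C/C
F2 | step 3 | (4S)-4-benzyl-3-{(2S)-2-[(S)-(3,4-diacetoxyphenyl)(hydroxy)methyl]but-3-enoyl}oxazolidin-2-one | O=C1OC[C@H](Cc2ccccc2)N1C(=O)[C@@H](C=C)[C@H](O)c1ccc(OC(C)=O)c(OC(C)=O)c1
F3 | step 3 | 1,2,3-tris(benzyloxy)-5-ethenylbenzene | C=Cc1cc(OCc2ccccc2)c(OCc2ccccc2)c(OCc2ccccc2)c1
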